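The terminal pyrogallol ring F is built, not attached. In ring F, carbons 3, 4 and 5 carry adjacent oxygens, and carbon 1, meta to carbons 3 and 5, carries the oxygen bound to E4. An aryl ynol ether supplies carbons 1 (with that oxygen) and 6; a 3,4-dialkoxycyclobutenone supplies carbons 2, 3, 4 and 5 (its carbonyl carbon). One thermal Danheiser benzannulation forms the 1–2, 5–6 and 4–5 bonds and closes ring F, so no aryl ether coupling is needed at the doubly flanked E4 oxygen. The precursor is the permethylated ABCDE pentamer with an ethynyl ether at E4, assembled by iterative aryl ether formation and Dakin-type oxidation; BBr3 finally cleaves fifteen alkyl ethers.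

Key step: step 13

Remark on lettering: rings run from A (2,4,6-trioxygenated end) to F (3,4,5-trioxygenated end). Rings B and D carry the ether oxygen towards ring A on position 1 and the ether oxygen towards ring F on position 2. Rings C and E are linked through positions 1 (towards A) and 4 (towards F). Ring F is numbered from the carbon that bears the ether oxygen (carbon 1 of ring F); its carbons 3, 4 and 5 carry oxygen. The target has no stereocentre.

Assumption: compounds 1, 4, 8, 18, 24 and 25 are taken as purchasable.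

Step 1
Reactants: 1 5-fluoro-1,2,3-trimethoxybenzene
Product: 3 6-fluoro-2,3,4-trimethoxybenzaldehyde, via aryllithium 2 (not isolated)
Conditions: n-BuLi, THF, −78 °C; DMF, −78 → 0 °C; aq NH4Cl
Reagents that add atoms: N,N-dimethylformamide, CN(C)C=O
Why: Directed ortho-lithiation and formylation: the two ring hydrogens of 1 are equivalent and each lies between fluorine and methoxy, so only one aldehyde can form, and −78 °C keeps the ortho-fluoroaryllithium 2 from eliminating LiF.

Step 2
Reactants: 4 2,4,6-trimethoxyphenol; 3 6-fluoro-2,3,4-trimethoxybenzaldehyde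
Product: 5 AB aldehyde 2,3,4-trimethoxy-6-(2,4,6-trimethoxyphenoxy)benzaldehyde
Conditions: Cs2CO3, DMSO, 110 °C, Ar
Reagents that add atoms: none
Why: Nucleophilic aromatic substitution (addition–elimination) forming the A1–O–B1 ether: the ortho-formyl group activates the fluoride towards the hindered but electron-rich phenoxide, and no metal catalyst has to cope with two ortho substituents.

Step 3
Reactants: 5 AB aldehyde
Product: 7 AB phenol 2,3,4-trimethoxy-6-(2,4,6-trimethoxyphenoxy)phenol, via AB formate 6 (not isolated)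
Conditions: mCPBA, CH2Cl2, 0 → 23 °C; then K2CO3 (cat.), MeOH, 0 °C, Ar
Reagents that add atoms: 3-chloroperoxybenzoic acid, OOC(=O)c1cccc(Cl)c1
Why: Baeyer–Villiger oxidation of an aryl aldehyde (Dakin-type): the aryl group, flanked by two oxygen substituents, should migrate in preference to hydride, and formate 6 is methanolysed to reveal the B2 hydroxyl.

Step 4
Reactants: 7 AB phenol; 8 4-bromo-2,6-dimethoxybenzaldehyde
Product: 9 ABC aldehyde 2,6-dimethoxy-4-[2,3,4-trimethoxy-6-(2,4,6-trimethoxyphenoxy)phenoxy]benzaldehyde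
Conditions: CuI (10 mol %), picolinic acid (20 mol %), K3PO4, DMSO, 90 °C, Ar
Reagents that add atoms: none
Why: Ullmann-type copper-catalysed O-arylation forming the B2–O–C1 ether: this ligand system is suited to di-ortho-substituted phenols, and the bromide of 8 is unhindered and activated by its para-formyl group.

Step 5
Reactants: 9 ABC aldehyde
Product: 11 ABC phenol 2,6-dimethoxy-4-[2,3,4-trimethoxy-6-(2,4,6-trimethoxyphenoxy)phenoxy]phenol, via ABC formate 10 (not isolated)
Conditions: mCPBA, CH2Cl2, 0 → 23 °C; then K2CO3 (cat.), MeOH, 0 °C, Ar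
Reagents that add atoms: 3-chloroperoxybenzoic acid, OOC(=O)c1cccc(Cl)c1
Why: Baeyer–Villiger oxidation (Dakin-type) of a 2,6-dimethoxy-4-aryloxybenzaldehyde, whose very electron-rich aryl group migrates readily; methanolysis of formate 10 reveals the C4 hydroxyl.

Step 6
Reactants: 11 ABC phenol; 3 6-fluoro-2,3,4-trimethoxybenzaldehyde
Product: 12 ABCD aldehyde (11 arylated on its C4 oxygen by a 2-formyl-3,4,5-trimethoxyphenyl group; CHO on D2)
Conditions: Cs2CO3, DMSO, 110 °C, Ar
Reagents that add atoms: none
Why: Nucleophilic aromatic substitution as in step 2, forming the C4–O–D1 ether: the 2,6-dimethoxyphenoxide of 11 has the same local environment as that of 4 and displaces the ortho-formyl-activated fluoride.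

Step 7
Reactants: 12 ABCD aldehyde
Product: 14 ABCD phenol (OH on D2), via ABCD formate 13 (not isolated)
Conditions: mCPBA, CH2Cl2, 0 → 23 °C; then K2CO3 (cat.), MeOH, 0 °C, Ar
Reagents that add atoms: 3-chloroperoxybenzoic acid, OOC(=O)c1cccc(Cl)c1
Why: Baeyer–Villiger oxidation (Dakin-type) as in step 3, the ring D aldehyde being the only oxidisable carbonyl; methanolysis of formate 13 reveals the D2 hydroxyl.

Step 8
Reactants: 14 ABCD phenol; 8 4-bromo-2,6-dimethoxybenzaldehyde
Product: 15 ABCDE aldehyde (14 arylated on its D2 oxygen by a 4-formyl-3,5-dimethoxyphenyl group; CHO on E4)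
Conditions: CuI (10 mol %), picolinic acid (20 mol %), K3PO4, DMSO, 90 °C, Ar
Reagents that add atoms: none
Why: Ullmann-type copper-catalysed O-arylation as in step 4, forming the D2–O–E1 ether between a hindered phenol and an unhindered, formyl-activated aryl bromide.

Step 9
Reactants: 15 ABCDE aldehyde
Product: 17 ABCDE phenol (permethylated pentamer with free OH on E4), via ABCDE formate 16 (not isolated)
Conditions: mCPBA, CH2Cl2, 0 → 23 °C; then K2CO3 (cat.), MeOH, 0 °C, Ar
Reagents that add atoms: 3-chloroperoxybenzoic acid, OOC(=O)c1cccc(Cl)c1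
Why: Baeyer–Villiger oxidation (Dakin-type) as in step 5; methanolysis of formate 16 reveals the E4 hydroxyl, the only free phenol in the molecule.

Step 10
Reactants: 17 ABCDE phenol; 18 trichloroethylene
Product: 20 (E)-1,2-dichlorovinyl ether of the pentamer at E4, via dichloroacetylene 19 (not isolated)
Conditions: K2CO3, DMF, 70 °C
Reagents that add atoms: none
Why: Base-mediated vinylation of a phenol with trichloroethylene: dehydrochlorination gives dichloroacetylene 19 in low concentration, and anti addition of the phenoxide gives the E dichlorovinyl ether, a reaction of oxygen on a small sp carbon that tolerates the two flanking methoxy groups.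

Step 11
Reactants: 20 (E)-1,2-dichlorovinyl ether
Product: 23 ethynyl ether of the ABCDE pentamer at E4, via chloroethynyl ether 21 (not isolated), via lithium acetylide 22 (not isolated)
Conditions: n-BuLi (2.4 equiv), THF, −78 → −40 °C; MeOH, −78 °C; cold neutral work-up, used at once
Reagents that add atoms: none
Why: Dehydrochlorination followed by lithium–chlorine exchange, the standard ynol ether synthesis from 1,2-dichlorovinyl ethers, gives acetylide 22, which is protonated cold; the E3 and E5 methoxy groups shield the ynol ether, and all other groups are methyl ethers inert to n-BuLi at this temperature.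

Step 12
Reactants: 24 methoxyacetyl chloride; 25 ethoxyacetylene
Product: 27 racemic 3-ethoxy-4-methoxycyclobut-2-en-1-one, via methoxyketene 26 (not isolated)
Conditions: Et3N (slow addition), 25 (excess), Et2O, 0 → 23 °C
Reagents that add atoms: none
Why: Ketene–alkyne [2+2] cycloaddition: the carbonyl carbon of methoxyketene 26 bonds to the nucleophilic CH carbon of ethoxyacetylene, giving the 3-ethoxy-4-methoxy regioisomer as a racemate whose single stereocentre is erased in step 13.

Step 13
Reactants: 23 ethynyl ether of the ABCDE pentamer at E4; 27 racemic 3-ethoxy-4-methoxycyclobut-2-en-1-one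
Product: 32 hexamer phenol (ring F as 3-ethoxy-5-hydroxy-4-methoxyphenyl ether on the E4 oxygen), via vinylketene 28 (not isolated), via vinylcyclobutenone 29 (not isolated), via dienylketene 30 (not isolated), via cyclohexadienone 31 (not isolated)
Conditions: 27 (2.5 equiv, in portions), toluene, 80 → 110 °C, Ar; then K2CO3, MeOH, 23 °C
Reagents that add atoms: none
Why: Danheiser benzannulation: thermal four-electron ring opening of 27 (methoxy expected to rotate outward) gives vinylketene 28, whose carbonyl carbon (future carbon 5 of ring F) is attacked by the unsubstituted alkyne carbon of 23 (future carbon 6 of ring F) in a ketene–alkyne [2+2] that also joins carbon 1 to carbon 2 of ring F and gives vinylcyclobutenone 29. Reversible four-electron opening of 29 gives dienylketene 30, and ring F closes by a thermal disrotatory 6π electrocyclisation that forms the bond between its carbons 4 and 5 (six-membered carbocycle, cyclohexadienone 31), followed by keto–enol tautomerisation to the phenol. The closest known reaction type is the benzannulation of 3-alkoxycyclobutenones with alkoxy- and siloxyacetylenes, which gives resorcinol monoethers. No stereocentre appears in the product, since the sp3 centres of 27, 29 and 31 vanish on aromatisation. The one selectivity needed is the regiochemistry of the [2+2], secured by the oxygen-induced polarisation of the ynol ether, so that carbon 1 of ring F with its aryloxy group ends up 1,3 to the new hydroxyl on carbon 5; the flanking methoxy groups shield the alkyne, and the lack of a hydrogen beta to its oxygen excludes the retro-ene loss that limits alkyl ynol ethers. Only the dienylketene geometry with the vinyl group cis to the ketene can cyclise, so reversibility of the openings funnels material to 32, and the closing methanolysis returns any 32 that was O-acylated by 28.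

Step 14
Reactants: 32 hexamer phenol
Product: 33 CNP0218077.0 (target)
Conditions: BBr3 (large excess), CH2Cl2, −78 → 23 °C, Ar; MeOH, 0 °C; evaporation, size-exclusion chromatography in degassed MeOH
Reagents that add atoms: none
Why: Lewis acid-mediated cleavage of alkyl aryl ethers: boron coordinates each methoxy or ethoxy oxygen, bromide removes the alkyl group by SN2, and methanol releases the phenols, whereas diaryl ethers have no alkyl carbon to attack and should stay intact.

Compound list
1 | 5-fluoro-1,2,3-trimethoxybenzene | COc1cc(F)cc(OC)c1OC | starting material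
2 | (6-fluoro-2,3,4-trimethoxyphenyl)lithium (aryllithium, formed in the flask) | [Li]c1c(F)cc(OC)c(OC)c1OC | intermediate
3 | 6-fluoro-2,3,4-trimethoxybenzaldehyde (building block for rings B and D) | COc1cc(F)c(C=O)c(OC)c1OC | intermediate
4 | 2,4,6-trimethoxyphenol (ring A) | COc1cc(OC)c(O)c(OC)c1 | starting material
5 | AB aldehyde: 2,3,4-trimethoxy-6-(2,4,6-trimethoxyphenoxy)benzaldehyde (CHO on B2) | COc1cc(OC)c(Oc2cc(OC)c(OC)c(OC)c2C=O)c(OC)c1 | intermediate
6 | AB formate: 2,3,4-trimethoxy-6-(2,4,6-trimethoxyphenoxy)phenyl formate (formed in the flask) | COc1cc(OC)c(Oc2cc(OC)c(OC)c(OC)c2OC=O)c(OC)c1 | intermediate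
7 | AB phenol: 2,3,4-trimethoxy-6-(2,4,6-trimethoxyphenoxy)phenol (OH on B2) | COc1cc(OC)c(Oc2cc(OC)c(OC)c(OC)c2O)c(OC)c1 | intermediate
8 | 4-bromo-2,6-dimethoxybenzaldehyde (building block for rings C and E) | COc1cc(Br)cc(OC)c1C=O | starting material
9 | ABC aldehyde: 2,6-dimethoxy-4-[2,3,4-trimethoxy-6-(2,4,6-trimethoxyphenoxy)phenoxy]benzaldehyde (CHO on C4) | COc1cc(OC)c(Oc2cc(OC)c(OC)c(OC)c2Oc2cc(OC)c(C=O)c(OC)c2)c(OC)c1 | intermediate
10 | ABC formate: formate ester of 11 on the C4 oxygen (formed in the flask) | COc1cc(OC)c(Oc2cc(OC)c(OC)c(OC)c2Oc2cc(OC)c(OC=O)c(OC)c2)c(OC)c1 | intermediate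
11 | ABC phenol: 2,6-dimethoxy-4-[2,3,4-trimethoxy-6-(2,4,6-trimethoxyphenoxy)phenoxy]phenol (OH on C4) | COc1cc(OC)c(Oc2cc(OC)c(OC)c(OC)c2Oc2cc(OC)c(O)c(OC)c2)c(OC)c1 | intermediate
12 | ABCD aldehyde: 11 arylated on the C4 oxygen by 2-formyl-3,4,5-trimethoxyphenyl (CHO on D2) | COc1cc(OC)c(Oc2cc(OC)c(OC)c(OC)c2Oc2cc(OC)c(Oc3cc(OC)c(OC)c(OC)c3C=O)c(OC)c2)c(OC)c1 | intermediate
13 | ABCD formate: formate ester of 14 on the D2 oxygen (formed in the flask) | COc1cc(OC)c(Oc2cc(OC)c(OC)c(OC)c2Oc2cc(OC)c(Oc3cc(OC)c(OC)c(OC)c3OC=O)c(OC)c2)c(OC)c1 | intermediate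
14 | ABCD phenol: permethylated tetramer with free OH on D2 | COc1cc(OC)c(Oc2cc(OC)c(OC)c(OC)c2Oc2cc(OC)c(Oc3cc(OC)c(OC)c(OC)c3O)c(OC)c2)c(OC)c1 | intermediate
15 | ABCDE aldehyde: 14 arylated on the D2 oxygen by 4-formyl-3,5-dimethoxyphenyl (CHO on E4) | COc1cc(OC)c(Oc2cc(OC)c(OC)c(OC)c2Oc2cc(OC)c(Oc3cc(OC)c(OC)c(OC)c3Oc3cc(OC)c(C=O)c(OC)c3)c(OC)c2)c(OC)c1 | intermediate
16 | ABCDE formate: formate ester of 17 on the E4 oxygen (formed in the flask) | COc1cc(OC)c(Oc2cc(OC)c(OC)c(OC)c2Oc2cc(OC)c(Oc3cc(OC)c(OC)c(OC)c3Oc3cc(OC)c(OC=O)c(OC)c3)c(OC)c2)c(OC)c1 | intermediate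
17 | ABCDE phenol: permethylated pentamer with free OH on E4 | COc1cc(OC)c(Oc2cc(OC)c(OC)c(OC)c2Oc2cc(OC)c(Oc3cc(OC)c(OC)c(OC)c3Oc3cc(OC)c(O)c(OC)c3)c(OC)c2)c(OC)c1 | intermediate
18 | trichloroethylene | ClC=C(Cl)Cl | starting material
19 | dichloroacetylene (formed in the flask) | ClC#CCl | intermediate
20 | (E)-1,2-dichlorovinyl ether of the ABCDE pentamer at E4 | COc1cc(OC)c(Oc2cc(OC)c(OC)c(OC)c2Oc2cc(OC)c(Oc3cc(OC)c(OC)c(OC)c3Oc3cc(OC)c(O/C(Cl)=C\Cl)c(OC)c3)c(OC)c2)c(OC)c1 | intermediate
21 | chloroethynyl ether of the ABCDE pentamer at E4 (formed in the flask) | COc1cc(OC)c(Oc2cc(OC)c(OC)c(OC)c2Oc2cc(OC)c(Oc3cc(OC)c(OC)c(OC)c3Oc3cc(OC)c(OC#CCl)c(OC)c3)c(OC)c2)c(OC)c1 | intermediate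
22 | lithium acetylide of 23 (formed in the flask) | COc1cc(OC)c(Oc2cc(OC)c(OC)c(OC)c2Oc2cc(OC)c(Oc3cc(OC)c(OC)c(OC)c3Oc3cc(OC)c(OC#C[Li])c(OC)c3)c(OC)c2)c(OC)c1 | intermediate
23 | ethynyl ether of the ABCDE pentamer at E4 (aryl ynol ether, key-step precursor) | COc1cc(OC)c(Oc2cc(OC)c(OC)c(OC)c2Oc2cc(OC)c(Oc3cc(OC)c(OC)c(OC)c3Oc3cc(OC)c(OC#C)c(OC)c3)c(OC)c2)c(OC)c1 | intermediate
24 | methoxyacetyl chloride | COCC(=O)Cl | starting material
25 | ethoxyacetylene | C#COCC | starting material
26 | methoxyketene (formed in the flask) | COC=C=O | intermediate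
27 | racemic 3-ethoxy-4-methoxycyclobut-2-en-1-one | CCOC1=CC(=O)C1OC | intermediate
28 | vinylketene: (Z)-3-ethoxy-4-methoxybuta-1,3-dien-1-one (formed in the flask) | O=C=C/C(OCC)=C/OC | intermediate
29 | vinylcyclobutenone: racemic 3-(pentamer E4-oxy)-4-[(Z)-1-ethoxy-2-methoxyethenyl]cyclobut-2-en-1-one (formed in the flask) | COc1cc(OC)c(Oc2cc(OC)c(OC)c(OC)c2Oc2cc(OC)c(Oc3cc(OC)c(OC)c(OC)c3Oc3cc(OC)c(OC4=CC(=O)C4/C(OCC)=C/OC)c(OC)c3)c(OC)c2)c(OC)c1 | intermediate
30 | dienylketene: (3E,5Z)-3-(pentamer E4-oxy)-5-ethoxy-6-methoxyhexa-1,3,5-trien-1-one (formed in the flask) | COc1cc(OC)c(Oc2cc(OC)c(OC)c(OC)c2Oc2cc(OC)c(Oc3cc(OC)c(OC)c(OC)c3Oc3cc(OC)c(O/C(C=C=O)=C/C(OCC)=C/OC)c(OC)c3)c(OC)c2)c(OC)c1 | intermediate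
31 | cyclohexadienone: racemic 3-(pentamer E4-oxy)-5-ethoxy-6-methoxycyclohexa-2,4-dien-1-one (formed in the flask) | COc1cc(OC)c(Oc2cc(OC)c(OC)c(OC)c2Oc2cc(OC)c(Oc3cc(OC)c(OC)c(OC)c3Oc3cc(OC)c(OC4=CC(=O)C(OC)C(OCC)=C4)c(OC)c3)c(OC)c2)c(OC)c1 | intermediate
32 | hexamer phenol: ABCDE pentamer carrying ring F as 3-ethoxy-5-hydroxy-4-methoxyphenyl on the E4 oxygen | COc1cc(OC)c(Oc2cc(OC)c(OC)c(OC)c2Oc2cc(OC)c(Oc3cc(OC)c(OC)c(OC)c3Oc3cc(OC)c(Oc4cc(O)c(OC)c(OCC)c4)c(OC)c3)c(OC)c2)c(OC)c1 | intermediate
33 | CNP0218077.0: hexameric phlorotannin with sixteen free hydroxyls and five diaryl ether bonds, no stereocentre | Oc1cc(O)c(Oc2cc(O)c(O)c(O)c2Oc2cc(O)c(Oc3cc(O)c(O)c(O)c3Oc3cc(O)c(Oc4cc(O)c(O)c(O)c4)c(O)c3)c(O)c2)c(O)c1 | target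

Total step count: 14.
Longest linear sequence: 13 steps (steps 1 to 11, then 13 and 14); step 12 is a one-step side branch.

Steps most likely to fail

Step 13 (key benzannulation). The ketene–alkyne cycloaddition may be outrun by self-condensation of the vinylketene or by thermal oligomerisation of the bulky aryl ynol ether, so that ring F never closes. The fallback brings ring F in preformed. It sets out from phenol 17, which is O-arylated with purchasable 5-iodo-1,2,3-trimethoxybenzene (COc1cc(I)cc(OC)c1OC) under CuI, picolinic acid, K3PO4, DMSO, 90 °C, conditions suited to di-ortho-substituted phenols. This should give the hexadecamethyl ether of the target F1. Treatment of F1 with BBr3 as in step 14 comes back to the route at 33.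

Step 11 (ynol ether release). The terminal ynol ether may be lost by hydration to the aryl acetate or by oligomerisation during protonation, work-up and concentration. The fallback avoids the free terminal alkyne. It sets out from 20, which is treated with n-BuLi as before, but acetylide 22 is quenched with Me3SiCl to give the (trimethylsilyl)ethynyl ether of the pentamer F2, expected to survive chromatography and storage. Heating F2 with 27 in toluene as in step 13 should give the C-silylated hexamer phenol F3, with silicon on carbon 6 of ring F (between the aryloxy-bearing and hydroxyl-bearing carbons), where it reinforces the polarisation of the alkyne. Ipso-protodesilylation of this electron-rich arylsilane with CF3CO2H in CH2Cl2 at 0 °C comes back to the route at 32.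

Step 14 (global dealkylation). Fifteen ether cleavages may stop short at buried positions, and the oxygen-sensitive hexadecaphenol may be lost by oxidation or irreversible adsorption during isolation. The fallback isolates the product through a stable derivative. It sets out from 32: after BBr3 and the methanol quench, the evaporated crude is peracetylated (Ac2O, pyridine, DMAP, 23 °C) to the hexadecaacetate of the target F4. F4 can be chromatographed on silica and separated from partly alkylated material, which can be resubmitted. Acid methanolysis of F4 (HCl generated from a catalytic amount of AcCl in degassed MeOH, 40 °C) gives only volatile co-products and comes back to the route at 33.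

Further compounds
F1 | step 13 | hexadecamethyl ether of the target (ring F as 3,4,5-trimethoxyphenyl on the E4 oxygen) | COc1cc(OC)c(Oc2cc(OC)c(OC)c(OC)c2Oc2cc(OC)c(Oc3cc(OC)c(OC)c(OC)c3Oc3cc(OC)c(Oc4cc(OC)c(OC)c(OC)c4)c(OC)c3)c(OC)c2)c(OC)c1
F2 | step 11 | (trimethylsilyl)ethynyl ether of the ABCDE pentamer at E4 | COc1cc(OC)c(Oc2cc(OC)c(OC)c(OC)c2Oc2cc(OC)c(Oc3cc(OC)c(OC)c(OC)c3Oc3cc(OC)c(OC#C[Si](C)(C)C)c(OC)c3)c(OC)c2)c(OC)c1
F3 | step 11 | hexamer phenol with ring F as 5-ethoxy-3-hydroxy-4-methoxy-2-(trimethylsilyl)phenyl on the E4 oxygen | COc1cc(OC)c(Oc2cc(OC)c(OC)c(OC)c2Oc2cc(OC)c(Oc3cc(OC)c(OC)c(OC)c3Oc3cc(OC)c(Oc4cc(OCC)c(OC)c(O)c4[Si](C)(C)C)c(OC)c3)c(OC)c2)c(OC)c1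
F4 | step 14 | hexadecaacetate of the target | CC(=O)Oc1cc(OC(C)=O)c(Oc2cc(OC(C)=O)c(OC(C)=O)c(OC(C)=O)c2Oc2cc(OC(C)=O)c(Oc3cc(OC(C)=O)c(OC(C)=O)c(OC(C)=O)c3Oc3cc(OC(C)=O)c(Oc4cc(OC(C)=O)c(OC(C)=O)c(OC(C)=O)c4)c(OC(C)=O)c3)c(OC(C)=O)c2)c(OC(C)=O)c1
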